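Dihydrocurcumin contains one E aryl enone, ring A–C1=C2–C3(=O) (chain numbered from the styryl CH, C1, to the benzylic CH2, C7), and the key step exploits it. The bond from C1 to the ring A carbon para to the phenol oxygen is made by Mizoroki–Heck arylation, which sets the E C1=C2 geometry in the same operation. The alkene partner is a vinyl ketone aldol, C1=C2–C3(=O)–C4–C5(OH), that already carries the C6–C7 arm and ring B. Keeping C5 as a carbinol avoids an unstable vinyl 1,3-diketone. Both phenols travel as tert-butyldimethylsilyl ethers; oxidation at C5 and desilylation finish the synthesis.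

Key step: step 6

Remark: the target and compound 12 are drawn as 3,5-diketones; both are expected to exist largely as the C3/C5 enol tautomer, which is the same compound.

Step 1
Reactants: 1 dihydroferulic acid, 3-(4-hydroxy-3-methoxyphenyl)propanoic acid
Product: 2 methyl 3-(4-hydroxy-3-methoxyphenyl)propanoate
Conditions: MeOH, cat. H2SO4, reflux
Reagents that add atoms: methanol, CO
Why: Fischer esterification in a large excess of methanol should convert the carboxylic acid into its methyl ester while the phenol, which is not etherified under these conditions, stays free.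

Step 2
Reactants: 2 methyl 3-(4-hydroxy-3-methoxyphenyl)propanoate
Product: 3 methyl 3-[4-(tert-butyldimethylsilyloxy)-3-methoxyphenyl]propanoate
Conditions: TBSCl, imidazole, DMF, rt
Reagents that add atoms: tert-butyldimethylsilyl chloride, CC(C)(C)[Si](C)(C)Cl
Why: Imidazole-promoted silylation of the only hydroxyl group should give the aryl silyl ether, a phenol mask that tolerates hydride at low temperature, BF3 at −78 °C, bicarbonate and the Dess–Martin reagent and is removed by fluoride at the end.

Step 3
Reactants: 3 methyl 3-[4-(tert-butyldimethylsilyloxy)-3-methoxyphenyl]propanoate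
Product: 5 3-[4-(tert-butyldimethylsilyloxy)-3-methoxyphenyl]propanal, via aluminium hemiacetal 4 (not isolated)
Conditions: i-Bu2AlH (1.1 equiv), toluene, −78 °C; then aq. potassium sodium tartrate
Reagents that add atoms: none
Why: Partial ester reduction with one equivalent of i-Bu2AlH at −78 °C should stop at the tetrahedral aluminium hemiacetal 4, which releases the aldehyde only on aqueous work-up, and the aryl silyl ether is inert to the hydride at this temperature.

Step 4
Reactants: 5 3-[4-(tert-butyldimethylsilyloxy)-3-methoxyphenyl]propanal; 6 2-(trimethylsilyloxy)-1,3-butadiene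
Product: 8 racemic 7-[4-(tert-butyldimethylsilyloxy)-3-methoxyphenyl]-5-hydroxyhept-1-en-3-one, via difluoroboron aldolate 7 (not isolated)
Conditions: BF3·OEt2 (1.1 equiv), 6 (1.5 equiv), CH2Cl2, −78 °C; then aq. NaHCO3
Reagents that add atoms: none
Why: In this Mukaiyama aldol addition the BF3-activated aldehyde is attacked by the silyl enol ether CH2 terminus of diene 6 to form the C4–C5 bond with the vinyl group carried along untouched, fluoride transfer removes the trimethylsilyl group, and hydrolysis of aldolate 7 frees the C5 carbinol, whose configuration is uncontrolled (racemic) and irrelevant because C5 becomes a carbonyl in step 7.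

Step 5
Reactants: 9 4-iodo-2-methoxyphenol
Product: 10 1-(tert-butyldimethylsilyloxy)-4-iodo-2-methoxybenzene
Conditions: TBSCl, imidazole, DMF, rt
Reagents that add atoms: tert-butyldimethylsilyl chloride, CC(C)(C)[Si](C)(C)Cl
Why: The same imidazole-promoted phenol silylation as in step 2 should mask the phenol so that no phenoxide can interfere with palladium or add to the enone during the coupling, and the aryl iodide is untouched.

Step 6
Reactants: 8 racemic 7-[4-(tert-butyldimethylsilyloxy)-3-methoxyphenyl]-5-hydroxyhept-1-en-3-one; 10 1-(tert-butyldimethylsilyloxy)-4-iodo-2-methoxybenzene (1.2 equiv)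
Product: 11 racemic (E)-1,7-bis[4-(tert-butyldimethylsilyloxy)-3-methoxyphenyl]-5-hydroxyhept-1-en-3-one
Conditions: Pd(OAc)2 (5 mol %), Bu4NCl (1.0 equiv), NaHCO3 (2.5 equiv), dry degassed DMF, 45 °C
Reagents that add atoms: none
Why: Zerovalent palladium, formed in situ from Pd(OAc)2 and stabilised by chloride from Bu4NCl, should insert into the C–I bond of 10; the arylpalladium species then adds syn across the C1=C2 vinyl group of 8 with the aryl group going to the unsubstituted C1 and palladium to C2, and after rotation about C1–C2 a syn β-hydride elimination of a C1 hydrogen releases the conjugated enone while NaHCO3 takes up HI and returns the catalyst. The closest known reaction type is the Mizoroki–Heck arylation of methyl vinyl ketone and related vinyl ketones with aryl iodides under ligand-free phase-transfer conditions, so the step applies established chemistry to a new substrate. No ring is closed and no stereocentre is created; the C5 carbinol stays racemic and disappears as a stereo-element in step 7. The step needs arylation at the terminal C1 and E geometry: the first follows from the polarisation of the vinyl ketone and the lower steric demand at its CH2 terminus, the second from the syn-insertion and syn-elimination sequence through the rotamer that places the aryl and acyl groups anti. It also needs the aldol unit to survive, which the weak bicarbonate base, the moderate temperature and the absence of amine or phosphine should secure against retro-aldol cleavage, dehydration and closure of the C5 hydroxyl onto C1, and the aryl silyl ethers should be inert to bicarbonate and chloride in dry DMF.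

Step 7
Reactants: 11 racemic (E)-1,7-bis[4-(tert-butyldimethylsilyloxy)-3-methoxyphenyl]-5-hydroxyhept-1-en-3-one
Product: 12 (E)-1,7-bis[4-(tert-butyldimethylsilyloxy)-3-methoxyphenyl]hept-1-ene-3,5-dione
Conditions: Dess–Martin periodinane (1.2 equiv), CH2Cl2, 0 °C to rt
Reagents that add atoms: none
Why: Dess–Martin oxidation of a β-hydroxy ketone is a standard mild entry to 1,3-diketones that should leave the enone, the aryl silyl ethers and the electron-rich rings alone when only a slight excess of reagent is used (to avoid further oxidation at C4), and it removes the only stereocentre.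

Step 8
Reactants: 12 (E)-1,7-bis[4-(tert-butyldimethylsilyloxy)-3-methoxyphenyl]hept-1-ene-3,5-dione
Product: 13 dihydrocurcumin, (E)-1,7-bis(4-hydroxy-3-methoxyphenyl)hept-1-ene-3,5-dione
Conditions: Bu4NF (2.4 equiv), AcOH (2.4 equiv), THF, 0 °C
Reagents that add atoms: none
Why: Fluoride-mediated desilylation of aryl silyl ethers is fast at 0 °C, and buffering Bu4NF with acetic acid keeps the medium near neutral so that the base-labile enolised β-diketone and the freed phenols are not exposed to phenoxide or retro-Claisen conditions.

Compound list
1 | dihydroferulic acid, 3-(4-hydroxy-3-methoxyphenyl)propanoic acid | COc1cc(CCC(=O)O)ccc1O | starting material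
2 | methyl 3-(4-hydroxy-3-methoxyphenyl)propanoate | COC(=O)CCc1ccc(O)c(OC)c1 | intermediate
3 | methyl 3-[4-(tert-butyldimethylsilyloxy)-3-methoxyphenyl]propanoate | COC(=O)CCc1ccc(O[Si](C)(C)C(C)(C)C)c(OC)c1 | intermediate
4 | racemic {3-[4-(tert-butyldimethylsilyloxy)-3-methoxyphenyl]-1-methoxypropoxy}diisobutylaluminium, the aluminium hemiacetal (not isolated) | COC(CCc1ccc(O[Si](C)(C)C(C)(C)C)c(OC)c1)O[Al](CC(C)C)CC(C)C | intermediate
5 | 3-[4-(tert-butyldimethylsilyloxy)-3-methoxyphenyl]propanal | O=CCCc1ccc(O[Si](C)(C)C(C)(C)C)c(OC)c1 | intermediate
6 | 2-(trimethylsilyloxy)-1,3-butadiene | C=CC(=C)O[Si](C)(C)C | starting material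
7 | racemic 7-[4-(tert-butyldimethylsilyloxy)-3-methoxyphenyl]-5-(difluoroboranyloxy)hept-1-en-3-one, the difluoroboron aldolate (not isolated) | C=CC(=O)CC(OB(F)F)CCc1ccc(O[Si](C)(C)C(C)(C)C)c(OC)c1 | intermediate
8 | racemic 7-[4-(tert-butyldimethylsilyloxy)-3-methoxyphenyl]-5-hydroxyhept-1-en-3-one | C=CC(=O)CC(O)CCc1ccc(O[Si](C)(C)C(C)(C)C)c(OC)c1 | intermediate
9 | 4-iodo-2-methoxyphenol | COc1cc(I)ccc1O | starting material
10 | 1-(tert-butyldimethylsilyloxy)-4-iodo-2-methoxybenzene | COc1cc(I)ccc1O[Si](C)(C)C(C)(C)C | intermediate
11 | racemic (E)-1,7-bis[4-(tert-butyldimethylsilyloxy)-3-methoxyphenyl]-5-hydroxyhept-1-en-3-one | COc1cc(/C=C/C(=O)CC(O)CCc2ccc(O[Si](C)(C)C(C)(C)C)c(OC)c2)ccc1O[Si](C)(C)C(C)(C)C | intermediate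
12 | (E)-1,7-bis[4-(tert-butyldimethylsilyloxy)-3-methoxyphenyl]hept-1-ene-3,5-dione | COc1cc(/C=C/C(=O)CC(=O)CCc2ccc(O[Si](C)(C)C(C)(C)C)c(OC)c2)ccc1O[Si](C)(C)C(C)(C)C | intermediate
13 | dihydrocurcumin, (E)-1,7-bis(4-hydroxy-3-methoxyphenyl)hept-1-ene-3,5-dione | COc1cc(/C=C/C(=O)CC(=O)CCc2ccc(O)c(OC)c2)ccc1O | target

Total step count: 8 steps.
Longest linear sequence: 7 steps (steps 1, 2, 3, 4, 6, 7, 8 from dihydroferulic acid); the aryl iodide branch is 1 step (step 5).

Steps most likely to fail

Step 6. The coupling may be undermined by erosion of the aldol unit under warm basic conditions (retro-aldol cleavage, dehydration, or closure of the C5 hydroxyl onto C1 to a tetrahydropyranone). Polymerisation of the vinyl ketone before arylation and partial loss of an aryl silyl ether are further risks. The fallback sets out from 8 and returns at 11, replacing the Heck reaction by olefin cross-metathesis. Commercial 2-methoxy-4-vinylphenol would be silylated (TBSCl, imidazole, DMF) to 4-(tert-butyldimethylsilyloxy)-3-methoxystyrene F1. Cross-metathesis of 8 with an excess of F1 (second-generation Grubbs catalyst, CH2Cl2, 40 °C, neutral and base-free) should then give the E-enone 11 with loss of ethene.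

Step 4. The aldol may suffer from protodesilylation of the diene to methyl vinyl ketone followed by polymerisation. Acid-promoted ring closure of the new hydroxyl onto the vinyl ketone (or a cycloaddition-type pathway of the diene with the aldehyde) and a second aldol addition of the product are also possible. The fallback sets out from 5 and returns at 8, building the vinyl ketone in two stages. N-Methoxy-N-methylacetamide would be deprotonated with LiN(i-Pr)2 in THF at −78 °C to the lithium enolate of N-methoxy-N-methylacetamide F2. Its aldol addition to 5 should give racemic 5-[4-(tert-butyldimethylsilyloxy)-3-methoxyphenyl]-3-hydroxy-N-methoxy-N-methylpentanamide F3. Treatment of F3 with CH2=CHMgBr (3 equiv, THF, −78 to 0 °C, inverse quench into cold dilute acid to keep the released amine from adding to the enone) should give 8.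

Step 3. The partial reduction may run on to the primary alcohol or stall, giving mixtures of ester, aldehyde and alcohol through premature collapse of the aluminium hemiacetal. The fallback sets out from 3 and returns at 5 through a full reduction and re-oxidation. Excess i-Bu2AlH (2.5 equiv, CH2Cl2, −78 to 0 °C) should reduce 3 completely to 3-[4-(tert-butyldimethylsilyloxy)-3-methoxyphenyl]propan-1-ol F4. Oxidation of F4 with PhI(OAc)2 and catalytic TEMPO in CH2Cl2 at rt should stop at aldehyde 5.

Further compounds
F1 | step 6 | 4-(tert-butyldimethylsilyloxy)-3-methoxystyrene | C=Cc1ccc(O[Si](C)(C)C(C)(C)C)c(OC)c1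
F2 | step 4 | lithium enolate of N-methoxy-N-methylacetamide | C=C(O[Li])N(C)OC
F3 | step 4 | racemic 5-[4-(tert-butyldimethylsilyloxy)-3-methoxyphenyl]-3-hydroxy-N-methoxy-N-methylpentanamide | CON(C)C(=O)CC(O)CCc1ccc(O[Si](C)(C)C(C)(C)C)c(OC)c1
F4 | step 3 | 3-[4-(tert-butyldimethylsilyloxy)-3-methoxyphenyl]propan-1-ol | OCCCc1ccc(O[Si](C)(C)C(C)(C)C)c(OC)c1
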